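**Plan**

- Retrosynthesis: the 5-OH is first traced back to a 5-OMe. Ring B is then cut at C1'–C2' and C5'–C6' into a 2-ethynylchromone and an acetoacetate-derived 1-methoxy-1,3-bis(silyloxy)butadiene. The alkyne goes back to a C2 aldehyde, the pyrone (C2–C3, O1–C2) to a 2-hydroxyacetophenone plus a glyoxylate acetal ester, and ring A (C8–O, C4–C4a) to 3,4,5-trimethoxyphenol.
- Enabling feature: ring B is a resorcinol with its oxygens on C2' and C4', ortho and para to C1', the carbon bonded to C2 of ring C. A 1,1,3-trioxygenated diene places exactly this pattern on an alkyne carried at C2.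
- Forward order: ring A is bought and fully oxygenated (steps 1–3), ring C is closed (step 4), the C2 side chain becomes ethynyl (steps 5–6), ring B is built by [4+2] cycloaddition and aromatisation (step 9, diene from steps 7–8), and the chelated 5-O-methyl group is removed (step 10).
- Stereochemistry: the target has no stereocentre and no stereogenic double bond. The single sp3 stereocentre of the cycloadduct and the diene geometry disappear on aromatisation.

Key step: step 9

Remark (assumption): the silyl enol ether and the silyloxydiene made from methyl acetoacetate are drawn as Z isomers for definiteness. Any mixture of geometric isomers would serve, because both double bonds end up in the arene. Flavone numbering is used for ring positions.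

**Route**

Step 1
Reactants: 1 3,4,5-trimethoxyphenol
Product: 2 1-(6-hydroxy-2,3,4-trimethoxyphenyl)ethanone
Conditions: AcOH, BF3·OEt2, 85 °C; then H2O
Reagents that add atoms: acetic acid, CC(=O)O
Why: Friedel–Crafts acetylation promoted by BF3 should take place at one of the two equivalent, strongly activated positions ortho to the phenol, and the hydrogen-bonded ketone formed is deactivated towards a second acylation.

Step 2
Reactants: 2 1-(6-hydroxy-2,3,4-trimethoxyphenyl)ethanone
Product: 3 1-(3-bromo-2-hydroxy-4,5,6-trimethoxyphenyl)ethanone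
Conditions: NBS, MeCN, 0 °C → rt
Reagents that add atoms: N-bromosuccinimide, O=C1CCC(=O)N1Br
Why: Electrophilic aromatic bromination should occur at the only unsubstituted ring carbon, which lies ortho to the phenol and to a methoxy group and is far more reactive than the acetyl side chain.

Step 3
Reactants: 3 1-(3-bromo-2-hydroxy-4,5,6-trimethoxyphenyl)ethanone
Product: 4 1-(2-hydroxy-3,4,5,6-tetramethoxyphenyl)ethanone
Conditions: NaOMe (excess), CuBr (cat.), MeOH–DMF, 110 °C
Reagents that add atoms: sodium methoxide, C[O-].[Na+]
Why: Ullmann-type copper-catalysed methoxylation of an aryl bromide ortho to a phenoxide is a standard way to complete an oxygenation pattern of this kind, and the methyl ketone is held as its unreactive enolate/phenoxide.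

Step 4
Reactants: 4 1-(2-hydroxy-3,4,5,6-tetramethoxyphenyl)ethanone; 5 ethyl 2,2-diethoxyacetate
Product: 7 2-(diethoxymethyl)-5,6,7,8-tetramethoxy-4H-chromen-4-one, via diketone 6 (not isolated)
Conditions: NaH (3.5 equiv), THF, reflux; AcOH quench; then p-TsOH (cat.), EtOH, reflux
Reagents that add atoms: none
Why: Crossed Claisen condensation of the ketone enolate with the non-enolisable ester gives the 1,3-diketone (C2–C3 bond), and acid-catalysed cyclodehydration of a 2-hydroxyaryl 1,3-diketone is the classical chromone ring closure (O1–C2 bond), run in ethanol so that the acetal is kept.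

Step 5
Reactants: 7 2-(diethoxymethyl)-5,6,7,8-tetramethoxy-4H-chromen-4-one
Product: 8 5,6,7,8-tetramethoxy-4-oxo-4H-chromene-2-carbaldehyde
Conditions: HCO2H–H2O (4:1), 60 °C
Reagents that add atoms: water, O
Why: Acid-catalysed acetal hydrolysis in aqueous formic acid should be strong enough for an acetal deactivated by the electron-poor pyrone yet too mild to cleave the aryl methyl ethers.

Step 6
Reactants: 8 5,6,7,8-tetramethoxy-4-oxo-4H-chromene-2-carbaldehyde
Product: 9 2-ethynyl-5,6,7,8-tetramethoxy-4H-chromen-4-one
Conditions: dimethyl (1-diazo-2-oxopropyl)phosphonate, K2CO3, MeOH–THF, 0 °C → rt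
Reagents that add atoms: dimethyl (1-diazo-2-oxopropyl)phosphonate, COP(=O)(OC)C(=[N+]=[N-])C(C)=O
Why: Seyferth–Gilbert homologation in its Ohira–Bestmann form should convert this non-enolisable, electrophilic heteroaryl aldehyde into the terminal alkyne by olefination, loss of N2 and 1,2-shift under carbonate conditions mild enough for the pyrone.

Step 7
Reactants: 10 methyl acetoacetate
Product: 11 methyl (Z)-3-(trimethylsilyloxy)but-2-enoate
Conditions: Me3SiCl, Et3N, hexane, rt
Reagents that add atoms: chlorotrimethylsilane, C[Si](C)(C)Cl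
Why: O-Silylation of the enol of a β-keto ester (silyl enol ether formation) is routine for acetoacetates, and the amine hydrochloride is simply filtered off.

Step 8
Reactants: 11 methyl (Z)-3-(trimethylsilyloxy)but-2-enoate
Product: 12 (1Z)-1-methoxy-1,3-bis(trimethylsilyloxy)buta-1,3-diene
Conditions: LiN(iPr)2, THF, –78 °C; Me3SiCl, –78 → 0 °C
Reagents that add atoms: chlorotrimethylsilane, C[Si](C)(C)Cl
Why: Kinetic γ-deprotonation of the silyloxy crotonate and O-silylation of the resulting ester dienolate (silyl ketene acetal formation) is the standard preparation of 1,3-bis(silyloxy)dienes.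

Step 9
Reactants: 9 2-ethynyl-5,6,7,8-tetramethoxy-4H-chromen-4-one; 12 (1Z)-1-methoxy-1,3-bis(trimethylsilyloxy)buta-1,3-diene
Product: 14 2-(2,4-dihydroxyphenyl)-5,6,7,8-tetramethoxy-4H-chromen-4-one, via cyclohexadiene cycloadduct 13 (not isolated)
Conditions: 12 (3 equiv), PhMe, 80 °C, sealed tube; then 1 M HCl, THF, rt
Reagents that add atoms: none
Why: Proposed new method: the electron-rich diene 12 should add across the ethynyl group of 9 in a concerted but asynchronous [4+2] cycloaddition (at the polar extreme a Mukaiyama–Michael addition followed by closure onto the silyloxycarbenium carbon) to give the 1,4-cyclohexadiene 13 either way, and on acidic work-up both silyl groups are hydrolysed, the hemiketal carbon expels methanol and the dione tautomerises to the resorcinol. The closest known reaction type is the Diels–Alder reaction of 1-alkoxy-1,3-bis(silyloxy)butadienes with acetylenic ketones and esters, which gives resorcinols after loss of alcohol; here the acceptor is one vinylogue further out, the alkyne being conjugated to the C4 carbonyl through C2=C3 of the pyrone. Ring B closes as the six-membered ring of an intermolecular [4+2] cycloaddition, with C5'–C6' formed between the CH2 terminus of the diene and the terminal alkyne carbon and C1'–C2' between the ketene acetal carbon and the internal alkyne carbon. The only stereocentre, the ketal carbon of 13, arises as a racemate and is erased on aromatisation together with the diene geometry, so no stereocontrol is required. The step needs regioselectivity (2',4'- rather than 3',5'-dioxygenation) and chemoselectivity for the alkyne over C2=C3: the first comes from pairing the most nucleophilic diene terminus (CH2) with the terminal alkyne carbon, which is the unhindered δ-position of the vinylogous ynone, and the second from C2 being fully substituted and part of a vinylogous ester.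

Step 10
Reactants: 14 2-(2,4-dihydroxyphenyl)-5,6,7,8-tetramethoxy-4H-chromen-4-one
Product: 15 tamadone, 2-(2,4-dihydroxyphenyl)-5-hydroxy-6,7,8-trimethoxy-4H-chromen-4-one
Conditions: BCl3 (excess), CH2Cl2, –78 → 0 °C; then H2O
Reagents that add atoms: none
Why: Chelation-controlled Lewis-acid ether cleavage, in which BCl3 bridges the C4 carbonyl and the peri 5-methoxy oxygen so that chloride removes only that methyl group, is the usual selective 5-O-demethylation of polymethoxyflavones, and the excess reagent allows for the free ring B phenols.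

**Compound list**

1 | 3,4,5-trimethoxyphenol | COc1cc(O)cc(OC)c1OC | starting material
2 | 1-(6-hydroxy-2,3,4-trimethoxyphenyl)ethanone | CC(=O)c1c(O)cc(OC)c(OC)c1OC | intermediate
3 | 1-(3-bromo-2-hydroxy-4,5,6-trimethoxyphenyl)ethanone | CC(=O)c1c(O)c(Br)c(OC)c(OC)c1OC | intermediate
4 | 1-(2-hydroxy-3,4,5,6-tetramethoxyphenyl)ethanone | CC(=O)c1c(O)c(OC)c(OC)c(OC)c1OC | intermediate
5 | ethyl 2,2-diethoxyacetate | CCOC(OCC)C(=O)OCC | starting material
6 | 4,4-diethoxy-1-(2-hydroxy-3,4,5,6-tetramethoxyphenyl)butane-1,3-dione (not isolated) | CCOC(OCC)C(=O)CC(=O)c1c(O)c(OC)c(OC)c(OC)c1OC | intermediate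
7 | 2-(diethoxymethyl)-5,6,7,8-tetramethoxy-4H-chromen-4-one | CCOC(OCC)c1cc(=O)c2c(OC)c(OC)c(OC)c(OC)c2o1 | intermediate
8 | 5,6,7,8-tetramethoxy-4-oxo-4H-chromene-2-carbaldehyde | O=Cc1cc(=O)c2c(OC)c(OC)c(OC)c(OC)c2o1 | intermediate
9 | 2-ethynyl-5,6,7,8-tetramethoxy-4H-chromen-4-one | C#Cc1cc(=O)c2c(OC)c(OC)c(OC)c(OC)c2o1 | intermediate
10 | methyl acetoacetate | COC(=O)CC(C)=O | starting material
11 | methyl (Z)-3-(trimethylsilyloxy)but-2-enoate | COC(=O)/C=C(/C)O[Si](C)(C)C | intermediate
12 | (1Z)-1-methoxy-1,3-bis(trimethylsilyloxy)buta-1,3-diene | CO/C(O[Si](C)(C)C)=C/C(=C)O[Si](C)(C)C | intermediate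
13 | 2-[6-methoxy-4,6-bis(trimethylsilyloxy)cyclohexa-1,4-dien-1-yl]-5,6,7,8-tetramethoxy-4H-chromen-4-one (racemic, not isolated) | COC1(O[Si](C)(C)C)C=C(O[Si](C)(C)C)CC=C1c1cc(=O)c2c(OC)c(OC)c(OC)c(OC)c2o1 | intermediate
14 | 2-(2,4-dihydroxyphenyl)-5,6,7,8-tetramethoxy-4H-chromen-4-one | COc1c(OC)c(OC)c2c(=O)cc(-c3ccc(O)cc3O)oc2c1OC | intermediate
15 | tamadone, 2-(2,4-dihydroxyphenyl)-5-hydroxy-6,7,8-trimethoxy-4H-chromen-4-one | COc1c(OC)c(O)c2c(=O)cc(-c3ccc(O)cc3O)oc2c1OC | target

**Step count and risks**

Total steps: 10. Longest linear sequence: 8 (steps 1–6, 9, 10); the diene branch (steps 7–8) joins at step 9.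

Steps most likely to fail:

1. Step 9 (proposed new method). The alkyne is activated only through the C2=C3 bond, so cycloaddition may be outrun by thermal decay of the diene (silyl migration, adventitious hydrolysis). The polar pathway may also stop after the first C–C bond at an open-chain Michael adduct, or addition may turn to C2 of the pyrone. The fallback uses known chemistry and brings ring B in intact by a Baker–Venkataraman flavone synthesis. It sets out from 4. Esterification of the phenol with commercial 2,4-bis(benzyloxy)benzoic acid (EDC·HCl, DMAP, CH2Cl2) should give 2-acetyl-3,4,5,6-tetramethoxyphenyl 2,4-bis(benzyloxy)benzoate F1. KOH in pyridine at 50 °C should rearrange it to 1-[2,4-bis(benzyloxy)phenyl]-3-(2-hydroxy-3,4,5,6-tetramethoxyphenyl)propane-1,3-dione F2. p-TsOH in toluene at reflux should close ring C to 2-[2,4-bis(benzyloxy)phenyl]-5,6,7,8-tetramethoxy-4H-chromen-4-one F3. Hydrogenolysis (H2, Pd on carbon, EtOAc–MeOH) should remove both benzyl groups, and the route is rejoined at 14.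

2. Step 6. Under carbonate in methanol, methoxide may add to C2 of the pyrone with ring opening, or add in conjugate fashion to the newly formed acceptor-conjugated alkyne, so the product erodes as it forms. The fallback builds the alkyne into the pyrone instead of homologating an aldehyde. It sets out from 4. Claisen condensation of its dianion (LiN(SiMe3)2, THF, –78 → 0 °C) with commercial ethyl 3-(trimethylsilyl)propiolate should give 1-(2-hydroxy-3,4,5,6-tetramethoxyphenyl)-5-(trimethylsilyl)pent-4-yne-1,3-dione F4. Cyclodehydration (p-TsOH, PhMe, 80 °C) should give 5,6,7,8-tetramethoxy-2-[(trimethylsilyl)ethynyl]-4H-chromen-4-one F5. Buffered fluoride (Bu4NF, AcOH, THF, 0 °C) should remove the silyl group without methanolic base, and the route is rejoined at 9.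

3. Step 5. Hydrolysis of an acetal deactivated by the electron-poor pyrone may be slow, and forcing the acid may begin to cleave the peri 5-methyl ether or leave the aldehyde as a hydrate that resists drying. The fallback reaches the aldehyde by reduction and re-oxidation of an ester instead. It sets out from 4. Claisen condensation with diethyl oxalate (NaOEt, EtOH, reflux) should give ethyl 4-(2-hydroxy-3,4,5,6-tetramethoxyphenyl)-2,4-dioxobutanoate F6. This is cyclised without isolation (HCl, EtOH, reflux) to ethyl 5,6,7,8-tetramethoxy-4-oxo-4H-chromene-2-carboxylate F7. NaBH4 in MeOH at 0 °C should reduce the activated ester selectively to 2-(hydroxymethyl)-5,6,7,8-tetramethoxy-4H-chromen-4-one F8. Oxidation with MnO2 in CH2Cl2 should then give the aldehyde, and the route is rejoined at 8.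

**Further compounds**

F1 | step 9 | 2-acetyl-3,4,5,6-tetramethoxyphenyl 2,4-bis(benzyloxy)benzoate | CC(=O)c1c(OC)c(OC)c(OC)c(OC)c1OC(=O)c1ccc(OCc2ccccc2)cc1OCc1ccccc1
F2 | step 9 | 1-[2,4-bis(benzyloxy)phenyl]-3-(2-hydroxy-3,4,5,6-tetramethoxyphenyl)propane-1,3-dione | O=C(CC(=O)c1c(O)c(OC)c(OC)c(OC)c1OC)c1ccc(OCc2ccccc2)cc1OCc1ccccc1
F3 | step 9 | 2-[2,4-bis(benzyloxy)phenyl]-5,6,7,8-tetramethoxy-4H-chromen-4-one | COc1c(OC)c(OC)c2c(=O)cc(-c3ccc(OCc4ccccc4)cc3OCc3ccccc3)oc2c1OC
F4 | step 6 | 1-(2-hydroxy-3,4,5,6-tetramethoxyphenyl)-5-(trimethylsilyl)pent-4-yne-1,3-dione | C[Si](C)(C)C#CC(=O)CC(=O)c1c(O)c(OC)c(OC)c(OC)c1OC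
F5 | step 6 | 5,6,7,8-tetramethoxy-2-[(trimethylsilyl)ethynyl]-4H-chromen-4-one | C[Si](C)(C)C#Cc1cc(=O)c2c(OC)c(OC)c(OC)c(OC)c2o1
F6 | step 5 | ethyl 4-(2-hydroxy-3,4,5,6-tetramethoxyphenyl)-2,4-dioxobutanoate | CCOC(=O)C(=O)CC(=O)c1c(O)c(OC)c(OC)c(OC)c1OC
F7 | step 5 | ethyl 5,6,7,8-tetramethoxy-4-oxo-4H-chromene-2-carboxylate | CCOC(=O)c1cc(=O)c2c(OC)c(OC)c(OC)c(OC)c2o1
F8 | step 5 | 2-(hydroxymethyl)-5,6,7,8-tetramethoxy-4H-chromen-4-one | OCc1cc(=O)c2c(OC)c(OC)c(OC)c(OC)c2o1
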